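**Assumption:** stages run in one flask without isolation are counted as one step, and the target SMILES is read as the (2S)-flavanone.

## Retrosynthetic overview

1. Ring B is bought, not built: 3,5-dibromo-4-hydroxybenzaldehyde (1) + prenyl-Bpin (2) → aldehyde 3; Wittig with 4 → amide 5; ethynyl Grignard 6 → enynone 7 (ring B + C2–C3–C4 + C4a≡C5).
2. C6, C7, C8, C8a, both ring-A oxygens and the C8 prenyl come from methyl acetoacetate (8) + prenyl bromide (9) → keto ester 10, then TMSOTf (11) → bis(silyloxy)diene 12.
3. Key disconnection (one flask, two rings): ring A at C4a–C8a and C5–C6 ([4+2] of 7 with 12, then aromatisation to the 2′-hydroxychalcone in situ) and ring C at O1–C2 (asymmetric 6-endo oxa-Michael) → sophoranone 13.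
4. Ring order: B (purchased) → A (de novo benzannulation) → C (closure sets C2 = S, last bond formed). No protecting-group steps.

## Route

**Step 1**
Reactants: 1, 3,5-dibromo-4-hydroxybenzaldehyde; 2, 3-methylbut-2-en-1-ylboronic acid pinacol ester (2.6 equiv)
Product: 3, 4-hydroxy-3,5-bis(3-methylbut-2-en-1-yl)benzaldehyde
Conditions: Pd-PEPPSI-IPent (3 mol %), 5 M aq KOH, THF, 65 °C
Reagents that add atoms: prenyl-Bpin (2), CC(C)=CCB1OC(C)(C)C(C)(C)O1
Why: An α-selective (linear) allyl–aryl Suzuki–Miyaura coupling with a bulky NHC–Pd catalyst installs both prenyl groups ortho to the phenol, while the aldehyde, deactivated as the para-phenoxide under the basic conditions, resists allylboration; no stereocentre is formed.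

**Step 2**
Reactants: 3; 4, N-methoxy-N-methyl-2-(triphenylphosphoranylidene)acetamide (1.5 equiv)
Product: 5, (2E)-3-[4-hydroxy-3,5-bis(3-methylbut-2-en-1-yl)phenyl]-N-methoxy-N-methylprop-2-enamide
Conditions: toluene, 90 °C
Reagents that add atoms: ylide 4, CON(C)C(=O)C=P(c1ccccc1)(c1ccccc1)c1ccccc1
Why: Wittig olefination with a stabilised ylide gives the E-alkene and tolerates the free phenol; no stereocentre is formed.

**Step 3**
Reactants: 5; 6, ethynylmagnesium bromide (3.5 equiv)
Product: 7, (1E)-1-[4-hydroxy-3,5-bis(3-methylbut-2-en-1-yl)phenyl]pent-1-en-4-yn-3-one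
Conditions: THF, −20 → 0 °C; inverse quench into cold aq NaHSO4
Reagents that add atoms: ethynylmagnesium bromide (6), C#C[Mg]Br
Why: Weinreb ketone synthesis, in which the chelated tetrahedral intermediate stops at mono-addition and releases the terminal ynone on acidic quench; one extra equivalent of Grignard covers the phenol.

**Step 4**
Reactants: 8, methyl acetoacetate (1.5 equiv); 9, 1-bromo-3-methylbut-2-ene (prenyl bromide)
Product: 10, methyl 2-acetyl-5-methylhex-4-enoate (racemic)
Conditions: K2CO3, acetone, reflux
Reagents that add atoms: prenyl bromide (9), CC(C)=CCBr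
Why: Acetoacetic ester C-alkylation (SN2 at the primary allylic bromide); the new stereocentre is racemic and is erased in step 5.

**Step 5**
Reactants: 10; 11, trimethylsilyl trifluoromethanesulfonate (2.3 equiv)
Product: 12, 1-methoxy-2-(3-methylbut-2-en-1-yl)-1,3-bis(trimethylsilyloxy)buta-1,3-diene (E/Z mixture at C1=C2, used crude)
Conditions: Et3N (2.6 equiv), Et2O, 0 °C → rt; separate the ammonium triflate layer, concentrate
Reagents that add atoms: TMSOTf (11), C[Si](C)(C)OS(=O)(=O)C(F)(F)F
Why: Simchen-type double O-silylation of a β-keto ester (ketone enol ether first, then silylation at the ester oxygen with loss of a γ-methyl proton) gives the Chan-type 1,3-bis(silyloxy)diene directly; no stereocentre is formed.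

**Step 6 (key step, one flask)**
Reactants: 7; 12 (1.6 equiv)
Product: 13, sophoranone, (2S)-7-hydroxy-2-[4-hydroxy-3,5-bis(3-methylbut-2-en-1-yl)phenyl]-8-(3-methylbut-2-en-1-yl)-2,3-dihydro-4H-chromen-4-one
Conditions:
- (i) BSA (1.2 equiv), toluene, rt; then 12, 0 → 50 °C.
- (ii) MeOH–AcOH (50:1), rt, 30 min; evaporate and strip with toluene.
- (iii) quinidine-derived 9-epi-amino 3,5-bis(trifluoromethyl)phenyl thiourea (20 mol %), toluene, 0–25 °C. Confirm the sense of induction by CD on the first run; the quinine-derived pseudoenantiomer is the drop-in replacement if it is opposite.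

Reagents that add atoms: none (all atoms of 13 come from 7 and 12; the TMS groups from BSA and 12 and the OMe of 12 are lost in stage ii)
Why: Proposed new method: a thermal Diels–Alder of the O-silylated ynone with the bis(silyloxy)diene (diene CH2 terminus to the alkyne β-carbon, ketene-acetal carbon to the α-carbon) gives a 1-methoxy-1,3-bis(silyloxy)cyclohexa-2,5-diene that, on methanolysis, loses MeOH and the silyl groups to aromatise ring A as the 2′,4′-dihydroxy-3′-prenylchalcone (sophoradin, not isolated), whose 2′-OH then closes ring C by a 6-endo oxa-Michael addition in which the catalyst amine activates the phenol and the thiourea binds the carbonyl, directing attack to the Si face of the enone β-carbon and setting C2 as S; the closest known reactions are Chan/Brassard-diene–alkynone benzannulations and bifunctional-thiourea (chalcone-isomerase-type) cyclisations of 2′-hydroxychalcones, which have not been combined in one flask or run on a tri-phenolic chalcone.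

## Compound list

| No. | Name | SMILES | Role |
|---|---|---|---|
| 1 | 3,5-dibromo-4-hydroxybenzaldehyde | O=Cc1cc(Br)c(O)c(Br)c1 | starting material |
| 2 | 3-methylbut-2-en-1-ylboronic acid pinacol ester | CC(C)=CCB1OC(C)(C)C(C)(C)O1 | starting material |
| 3 | 4-hydroxy-3,5-bis(3-methylbut-2-en-1-yl)benzaldehyde | O=Cc1cc(CC=C(C)C)c(O)c(CC=C(C)C)c1 | intermediate |
| 4 | N-methoxy-N-methyl-2-(triphenylphosphoranylidene)acetamide | CON(C)C(=O)C=P(c1ccccc1)(c1ccccc1)c1ccccc1 | starting material |
| 5 | (2E)-3-[4-hydroxy-3,5-bis(3-methylbut-2-en-1-yl)phenyl]-N-methoxy-N-methylprop-2-enamide | CON(C)C(=O)/C=C/c1cc(CC=C(C)C)c(O)c(CC=C(C)C)c1 | intermediate |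
| 6 | ethynylmagnesium bromide | C#C[Mg]Br | starting material |
| 7 | (1E)-1-[4-hydroxy-3,5-bis(3-methylbut-2-en-1-yl)phenyl]pent-1-en-4-yn-3-one | C#CC(=O)/C=C/c1cc(CC=C(C)C)c(O)c(CC=C(C)C)c1 | intermediate |
| 8 | methyl acetoacetate | COC(=O)CC(C)=O | starting material |
| 9 | 1-bromo-3-methylbut-2-ene | CC(C)=CCBr | starting material |
| 10 | methyl 2-acetyl-5-methylhex-4-enoate (racemic) | COC(=O)C(CC=C(C)C)C(C)=O | intermediate |
| 11 | trimethylsilyl trifluoromethanesulfonate | C[Si](C)(C)OS(=O)(=O)C(F)(F)F | starting material |
| 12 | 1-methoxy-2-(3-methylbut-2-en-1-yl)-1,3-bis(trimethylsilyloxy)buta-1,3-diene | COC(O[Si](C)(C)C)=C(CC=C(C)C)C(=C)O[Si](C)(C)C | intermediate |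
| 13 | sophoranone, (2S)-7-hydroxy-2-[4-hydroxy-3,5-bis(3-methylbut-2-en-1-yl)phenyl]-8-(3-methylbut-2-en-1-yl)-2,3-dihydro-4H-chromen-4-one | CC(C)=CCc1cc([C@@H]2CC(=O)c3ccc(O)c(CC=C(C)C)c3O2)cc(CC=C(C)C)c1O | target |

## Summary

Total steps: 6.
Longest linear sequence: 4 (steps 1 → 2 → 3 → 6); the diene branch is steps 4 → 5 → 6.

Steps most likely to fail, with one fallback each:

1. **Step 6.** The oxa-Michael stage is reversible and acts on a chalcone with three free phenols and an electron-rich B ring, so the ee may be modest or erode with conversion; the enone C=C of 7 could also compete in the cycloaddition.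
   Fallback: set C2 by C–C instead of C–O bond formation. Diene 12 + but-3-yn-2-one gives 2,4-dihydroxy-3-prenylacetophenone; DMF-DMA then acid gives 7-hydroxy-8-prenylchromone; Pd(II)/t-BuPyOx-catalysed enantioselective conjugate addition of (4-hydroxy-3,5-diprenylphenyl)boronic acid gives 13.
2. **Step 1.** Double coupling on a free, acidic ortho-bromophenol may stall, some γ-coupled (1,1-dimethylallyl) isomer may form, and the aldehyde may be partly allylborated.
   Fallback: drop cross-coupling and C-prenylate the phenoxide of 4-hydroxybenzaldehyde directly with prenyl bromide in aq KOH, accepting a low yield of 3 from very cheap materials.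
3. **Step 3.** The terminal enynone 7 can be lost to conjugate addition of liberated MeNHOMe or phenoxide, or to polymerisation.
   Fallback: reach 7 by an oxidation route. Wittig of 3 with (triphenylphosphoranylidene)acetaldehyde gives the cinnamaldehyde; ethynylmagnesium bromide gives the enynol; MnO2 gives 7.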